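We hold no constants yet, so we begin with what needs none: the charges and the plateaus they leave.

| flask | substrate | reagent | free catalyst | remark | time |
|---|---|---|---|---|---|
| ash | 20 mM | 10 mM | 2 mM | run made earlier |  |
| larch | 20 mM | 12 mM | 2 mM | run made earlier |  |
| maple | 20 mM | 11 mM | 2 mM | run made earlier |  |
| alder | 21 mM | 14 mM | 2 mM | run made earlier |  |
| grey | 20 mM | 14.0 mM | 2.0 mM |  | 15 d |
| teal | 12 mM | 10.0 mM | 2.0 mM |  | 5.0 d |

- ash (time / d: product / %): 2.08: 49; 4.00: 49; 6.00: 51; 8.00: 48
- larch (time / d: product / %): 2.08: 60; 4.00: 59; 6.00: 61; 8.00: 58
- maple (time / d: product / %): 0.625: 35; 1.25: 50; 3.00: 54; 8.00: 58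
- alder (time / d: product / %): 0.625: 38; 1.25: 57; 3.00: 67; 8.00: 63

(standard deviation of a reading: 1.5 percentage points)

- what was read earlier has a scatter of 1.5 percentage points, one standard deviation

- which of the two ends with the higher amount of product, in percent of the substrate charged ("neither" if they lie within 2 percentage points) (grey / teal / neither)
- product at the end, in percent of the substrate charged, grey
- product at the end, in percent of the substrate charged, teal

Our first way to the end of a flask uses the charges. The product in ash and larch stays flat, and these flasks hold less reagent than substrate, so we treat reagent as the limiting reagent and take one product from one reagent. This gives the reagent ceiling, the charged reagent over the charged substrate: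

ceiling = [reagent] charged / [substrate] charged

grey: 14.0 mM / 20 mM = 70.0%
teal: 10.0 mM / 12 mM = 83.3%

The crossing lies at equal charges of reagent and substrate, and grey and teal both hold less reagent than substrate, so we place both on the reagent side of it.

Our second way uses the plateaus as read:

ash: ceiling 50.0%, mean reading 49.2%
larch: ceiling 60.0%, mean reading 59.5%

Here the two ways agree. They part at the last maple reading, 58%, which stands 3 percentage points above its ceiling of 55.0%, against a scatter of 1.5 points. We blame the reading: maple's previous one is 54%, their mean is 56.0%, and ash and larch show no climb.

Time remains. Maple reads 50% at 1.25 d, which is 90.9% of its ceiling. As our own rough guess, we stretch that time inversely with substrate and get 2.08 d for teal, shorter than its 5.0 d. So we commit to the ceilings, with teal ahead by 13 points.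

The forecast also says teal, with grey at 69.5%. For teal it gives 80%, below our ceiling, on the ground that “its substrate is lower, so the rate matters”.

The flasks give teal as the higher, with grey at 70.0% and teal at 83.3%.

    reagent + catalyst intermediate A → catalyst intermediate B (k = 52.6 M⁻¹ h⁻¹)
    catalyst intermediate B → free catalyst + product (k = 0.719 h⁻¹)
    substrate + free catalyst → catalyst intermediate A (k = 622 M⁻¹ h⁻¹)
    free catalyst → spent catalyst (k = 0.0199 h⁻¹)

Both flasks have come to rest at their ceilings of 70.0% and 83.3%. Grey's reagent falls under a fiftieth of its charge by 2.03 d, and its product still stands at 70.0% at 150 d. Teal already holds 82.7% product at 2.50 d, its reagent is 0% at 5.00 d, and waiting until 50.0 d makes no difference. Spent catalyst reaches 7.09% of teal's catalyst, yet that step makes no difference to its product.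

Teal recharged with 48 mM of substrate holds less reagent than substrate, so the ceiling of this flask is 20.8%. The computed flask gives 20.8% at 5.00 d, with 75.0% of the substrate still free.

The numbers in the tables stem from a simulated flask for substances that don't exist, noise included.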